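**Retrosynthetic overview**
1. Target 34 ⇐ oxidation at C29 of alcohol 33 ⇐ one-pot cage closure of acetoxyfulvene keto-imine 29: C16–C14 aldol (ring D), N19–C26 alkylation (ring F), hydration of the bridgehead iminium (C17–OH).
2. Rings A and B are grown on the 1,3-diketone of ring C (14): C11–C6 Michael addition to nitroalkene 18, O9–C10 cyclodehydration (ring B), Nef reaction, Claisen acylation at C13 with the chiral-pool unit C14–C29–C27–C26 (26), Knoevenagel closure C13=C12 (ring A).
3. Key disconnection C12–C24 (ring C): an acylketene released thermally from a dioxinone is C-acylated intramolecularly by the enamine tautomer of the ring E 1-pyrroline 12; this creates the quaternary C24 cis to the C21 tether.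
4. Enabling feature: C24 is the α-carbon of C17, the carbinolamine carbon shared by rings D, E and F (a masked ketimine, hence an enamine carbon); C12–C11–C10(–O9) of the seven-membered ring C is a masked 1,3-dicarbonyl (fulvene carbon C12, enol-ether carbon C10), the signature of an acylketene.
5. Ring order: E (asymmetric Michael addition, reductive cyclisation) → C → B → A → D and F together.

Key step: step 6

**Remarks**
- Atom numbers follow the order of the atoms in the target SMILES: C1, C2, O3 acetyl; O4 enol oxygen; ring A = C5, C6, C11, C12, C13; ring B = C6, C7, C8, O9, C10, C11; ring C = C10, C11, C12, C24, C21, C22, C23; ring D = C12, C13, C14, C16, C17, C24; ring E = C17, N19, C20, C21, C24; ring F = C14, C16, C17, N19, C26, C27, C29.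
- C24 (before step 6), C11, C5 and C6 (steps 8 to 14) are transient stereocentres whose epimers converge; they are drawn without configuration. C29 carries a defined but temporary configuration that is erased in step 18.
- Assumption: (S)-4-methyldihydrofuran-2(3H)-one is bought as a catalogue chemical, and the (1S,2S) catalyst of step 4 is taken to give the (S) centre at C21; if its facial sense is opposite, its antipode is used.

**Step 1**
Reactants: 1 2,2,6-trimethyl-4H-1,3-dioxin-4-one; 2 allyl bromide
Product: 3 6-(but-3-en-1-yl)-2,2-dimethyl-4H-1,3-dioxin-4-one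
Conditions: LiN(iPr)2, THF/DMPU, −78 °C; then 2, −78 to −20 °C
Reagents that add atoms: none
Why: γ-deprotonation gives the extended lithium dienolate, which is alkylated at the exocyclic carbon (C23) by the reactive allylic bromide (vinylogous enolate alkylation), installing C22 and C21.

**Step 2**
Reactants: 3 butenyl dioxinone
Product: 5 3-(2,2-dimethyl-4-oxo-4H-1,3-dioxin-6-yl)propanal, via diol 4 (not isolated)
Conditions: OsO4 (2 mol%), NaIO4, 2,6-lutidine, dioxane/H2O, rt
Reagents that add atoms: sodium periodate, [Na+].[O-]I(=O)(=O)=O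
Why: the electron-rich terminal alkene is dihydroxylated and cleaved in preference to the electron-poor trisubstituted dioxinone alkene (Lemieux–Johnson oxidation), giving the C21 aldehyde.

**Step 3**
Reactants: 5 aldehyde; 6 nitromethane
Product: 8 2,2-dimethyl-6-[(3E)-4-nitrobut-3-en-1-yl]-4H-1,3-dioxin-4-one, via nitro alcohol 7 (not isolated)
Conditions: MeNO2, Et3N (cat.), THF, 0 °C; then MsCl, Et3N, CH2Cl2, −10 °C
Reagents that add atoms: none
Why: Henry addition followed by mesylation and E1cB elimination gives the conjugated (E)-nitroalkene that carries C20 and N19.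

**Step 4**
Reactants: 8 nitroalkene; 9 butan-2-one
Product: 10 6-[(3S)-4-methyl-3-(nitromethyl)-5-oxohexyl]-2,2-dimethyl-4H-1,3-dioxin-4-one
Conditions: 9 (10 equiv), 1-[(1S,2S)-2-aminocyclohexyl]-3-[3,5-bis(trifluoromethyl)phenyl]thiourea (10 mol%), PhCO2H (10 mol%), toluene, rt
Reagents that add atoms: none
Why: asymmetric enamine Michael addition of the ethyl ketone through its more substituted enamine to the thiourea-bound nitroalkene sets C21 under catalyst control, while the epimers at C24 converge in step 6.

**Step 5**
Reactants: 10 γ-nitro ketone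
Product: 12 6-{2-[(3S)-4,5-dimethyl-3,4-dihydro-2H-pyrrol-3-yl]ethyl}-2,2-dimethyl-4H-1,3-dioxin-4-one, via amino ketone 11 (not isolated)
Conditions: Zn, aq. HCl, EtOH, 0 °C to rt
Reagents that add atoms: none
Why: reduction of the nitro group to the primary amine is followed by spontaneous five-membered ketimine formation with the C17 ketone (reductive cyclisation of a γ-nitro ketone), which closes ring E.

**Step 6**
Reactants: 12 pyrroline dioxinone
Product: 14 (3aS,8aR)-1,8a-dimethyl-3,3a,4,5-tetrahydrocyclohepta[c]pyrrole-6,8(7H,8aH)-dione, via acylketene 13 (not isolated)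
Conditions: toluene (0.005 M), pyridinium p-toluenesulfonate (5 mol%), 110 °C
Reagents that add atoms: none
Why: Proposed new method: heating expels acetone from the dioxinone by retro-(4+2) cleavage to give acylketene 13, whose sp carbon C12 is attacked by C24 of the secondary enamine tautomer of the 1-pyrroline while the N–H is passed to the ketene oxygen (aza-ene-type C-acylation), which returns the ketimine and leaves ring C as an enolisable 1,3-diketone; the closest known reactions are the capture of dioxinone-derived acylketenes by enamines and enol ethers (C-acylation or oxa-(4+2) addition) and the intramolecular capture of acylketenes by tethered hydroxyl and amino groups in macrocyclisations. Ring C closes as a seven-membered ring by addition to the ketene carbon (7-exo with respect to the ketene C=O, the C11=C12 bond ending as the endocyclic enol). The quaternary stereocentre C24 is controlled by C21: the enamine carbon is planar in the five-membered ring, attack must follow its p-orbital, and the four-atom tether on the neighbouring C21 reaches only the face on which it stands, so that C12 enters cis to C22 and both C24 epimers of 12 converge. The step needs carbon-over-nitrogen and C24-over-C16 selectivity, which ring size secures (C24 gives the seven-membered ring, whereas N19 would have to close a bridged eight-membered lactam and C16 a nine-membered ring), and it needs intramolecular capture, which high dilution secures.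

**Step 7**
Reactants: 15 3-[(tert-butyldimethylsilyl)oxy]propanal; 16 nitroethane
Product: 18 tert-butyldimethyl{[(3E)-4-nitropent-3-en-1-yl]oxy}silane, via nitro alcohol 17 (not isolated)
Conditions: EtNO2, Et3N (cat.), THF, 0 °C; then MsCl, Et3N, CH2Cl2, −10 °C to rt
Reagents that add atoms: none
Why: Henry addition and dehydration give the trisubstituted (E)-nitroalkene, an electrophilic equivalent of the C6–C5(=O)–C13 acetyl unit that already carries C7, C8 and O9.

**Step 8**
Reactants: 14 bicyclic diketone imine; 18 nitroalkene
Product: 20 tricyclic nitro enol ether (rings B, C, E), via Michael adduct 19 (not isolated)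
Conditions: Et3N (10 mol%), THF, rt; then HCl (1.25 M in MeOH), 0 °C to rt
Reagents that add atoms: none
Why: the acidic cyclic 1,3-diketone adds through C11 to the nitroalkene (Michael addition of a 1,3-dicarbonyl), and acid then removes the silyl ether and closes ring B by hemiketalisation and dehydration at C10, the carbonyl not shielded by the quaternary C24 (4,4-disubstituted cyclic 1,3-diones likewise form their enol ethers at the remote carbonyl), which also erases the C11 stereocentre.

**Step 9**
Reactants: 20 nitro enol ether
Product: 21 tricyclic methyl ketone (acetyl group on C6)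
Conditions: NaOMe, MeOH, 0 °C; then aq. TiCl3, NH4OAc, rt
Reagents that add atoms: water, O
Why: the secondary nitronate is reduced by TiCl3 to the imine and hydrolysed in the buffered medium to the C5 ketone (reductive Nef reaction), conditions that spare the vinylogous ester and the cyclic ketimine.

**Step 10**
Reactants: 22 (S)-4-methyldihydrofuran-2(3H)-one
Product: 23 (3S,4R)-3-hydroxy-4-methyldihydrofuran-2(3H)-one
Conditions: LiN(iPr)2, THF, −78 °C; then 3-phenyl-2-(phenylsulfonyl)oxaziridine, −78 °C
Reagents that add atoms: 3-phenyl-2-(phenylsulfonyl)oxaziridine, O=S(=O)(c1ccccc1)N1OC1c1ccccc1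
Why: the lithium enolate is oxidised by the N-sulfonyloxaziridine on the face anti to the neighbouring methyl group, giving the trans hydroxy lactone (enolate hydroxylation); this oxygen later becomes the C29 ketone oxygen.

**Step 11**
Reactants: 23 hydroxy lactone
Product: 24 (3S,4R)-3-[(tert-butyldimethylsilyl)oxy]-4-methyldihydrofuran-2(3H)-one
Conditions: TBSCl, imidazole, DMF, rt
Reagents that add atoms: tert-butyldimethylsilyl chloride, CC(C)(C)[Si](C)(C)Cl
Why: silylation of the secondary alcohol protects the future C29 oxygen through the enolate and Lewis-acid steps.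

**Step 12**
Reactants: 24 silyloxy lactone
Product: 25 (2S,3R)-2-[(tert-butyldimethylsilyl)oxy]-4-hydroxy-N-methoxy-N,3-dimethylbutanamide
Conditions: MeNH(OMe)·HCl, iPrMgCl, THF, −20 °C
Reagents that add atoms: N,O-dimethylhydroxylamine hydrochloride, CNOC.Cl
Why: the magnesium amide of N,O-dimethylhydroxylamine opens the lactone to the N-methoxy-N-methyl amide (amide formation from a lactone) and frees the C26 hydroxyl.

**Step 13**
Reactants: 25 hydroxy amide
Product: 26 (2S,3S)-2-[(tert-butyldimethylsilyl)oxy]-4-chloro-N-methoxy-N,3-dimethylbutanamide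
Conditions: PPh3, CCl4, CH2Cl2, 0 °C to rt
Reagents that add atoms: carbon tetrachloride, ClC(Cl)(Cl)Cl
Why: Appel chlorination converts the primary alcohol into the chloride under neutral conditions, which blocks relactonisation and installs the latent alkylating carbon C26.

**Step 14**
Reactants: 21 tricyclic methyl ketone; 26 chloro amide
Product: 27 β-diketone C5(=O)–C13H2–C14(=O) carrying the C29–C27–C26 chain
Conditions: LiN(iPr)2, THF, −78 °C; then 26, −78 to −30 °C
Reagents that add atoms: none
Why: kinetic deprotonation of the methyl ketone at C13 and acylation by the N-methoxy-N-methyl amide, whose chelated tetrahedral adduct collapses only on work-up, gives the β-diketone without over-addition (crossed Claisen acylation).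

**Step 15**
Reactants: 27 β-diketone
Product: 28 hydroxyfulvene ketone (rings A, B, C, E)
Conditions: TiCl4, pyridine, THF, 0 °C to rt
Reagents that add atoms: none
Why: TiCl4/pyridine-mediated Knoevenagel condensation of the β-diketone carbon C13 with the ring C carbonyl C12, a 5-exo-trig closure (attack at C10 would be 5-endo-trig) of the kind known for active methylene compounds and pyranone-type vinylogous ester carbonyls, closes ring A, and the product enolises to the hydrogen-bonded hydroxyfulvene, which erases the C6 stereocentre.

**Step 16**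
Reactants: 28 hydroxyfulvene ketone
Product: 29 acetoxyfulvene ketone
Conditions: NaN(SiMe3)2, THF, −78 °C; then AcCl, −78 °C
Reagents that add atoms: acetyl chloride, CC(=O)Cl
Why: the vinylogous acid is deprotonated selectively and the resulting oxygen anion is acetylated by the acyl chloride at low temperature faster than the neutral ketimine can react (O-acylation of an enolate).

**Step 17**
Reactants: 29 acetoxyfulvene ketone
Product: 33 hexacyclic triol (C29 alcohol of the target), via iodide 30 (not isolated), via hydroxy imine 31 (not isolated), via iminium iodide 32 (not isolated)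
Conditions: NaI, pyridinium p-toluenesulfonate (10 mol%), MeCN, 80 °C; then HF·pyridine, pyridine, THF, 0 °C; then aq. NaHCO3
Reagents that add atoms: water, O
Why: chloride–iodide exchange, reversible aldol addition of the enamine tautomer (C16) to the C14 ketone (ring D) and irreversible N-alkylation of the imine nitrogen by C26 (ring F) funnel the material through the only C14 epimer whose C29 arm stands cis-diaxial to N19, after which fluoride removes the silyl ether and water adds to the bridgehead iminium to give the C17 carbinolamine, whose configuration is fixed by the three rings it joins.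

**Step 18**
Reactants: 33 hexacyclic triol
Product: 34 target CNP0309418.1
Conditions: Dess–Martin periodinane, pyridine, CH2Cl2, 0 °C
Reagents that add atoms: none
Why: Dess–Martin oxidation of the only secondary alcohol under buffered conditions gives the C29 ketone without cleaving the adjacent tertiary carbinol or enolising C27 (alcohol oxidation).

**Compound list**
1 | 2,2,6-trimethyl-4H-1,3-dioxin-4-one | CC1=CC(=O)OC(C)(C)O1 | starting material
2 | allyl bromide | C=CCBr | starting material
3 | 6-(but-3-en-1-yl)-2,2-dimethyl-4H-1,3-dioxin-4-one | C=CCCC1=CC(=O)OC(C)(C)O1 | intermediate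
4 | 6-(3,4-dihydroxybutyl)-2,2-dimethyl-4H-1,3-dioxin-4-one (not isolated) | OCC(O)CCC1=CC(=O)OC(C)(C)O1 | intermediate
5 | 3-(2,2-dimethyl-4-oxo-4H-1,3-dioxin-6-yl)propanal | O=CCCC1=CC(=O)OC(C)(C)O1 | intermediate
6 | nitromethane | C[N+](=O)[O-] | starting material
7 | 6-(3-hydroxy-4-nitrobutyl)-2,2-dimethyl-4H-1,3-dioxin-4-one (not isolated) | O=[N+]([O-])CC(O)CCC1=CC(=O)OC(C)(C)O1 | intermediate
8 | 2,2-dimethyl-6-[(3E)-4-nitrobut-3-en-1-yl]-4H-1,3-dioxin-4-one | O=[N+]([O-])/C=C/CCC1=CC(=O)OC(C)(C)O1 | intermediate
9 | butan-2-one | CCC(C)=O | starting material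
10 | 6-[(3S)-4-methyl-3-(nitromethyl)-5-oxohexyl]-2,2-dimethyl-4H-1,3-dioxin-4-one (C24 epimers) | CC(=O)C(C)[C@@H](C[N+](=O)[O-])CCC1=CC(=O)OC(C)(C)O1 | intermediate
11 | 6-[(3S)-3-(aminomethyl)-4-methyl-5-oxohexyl]-2,2-dimethyl-4H-1,3-dioxin-4-one (not isolated) | CC(=O)C(C)[C@@H](CN)CCC1=CC(=O)OC(C)(C)O1 | intermediate
12 | 6-{2-[(3S)-4,5-dimethyl-3,4-dihydro-2H-pyrrol-3-yl]ethyl}-2,2-dimethyl-4H-1,3-dioxin-4-one (C24 epimers) | CC1=NC[C@@H](CCC2=CC(=O)OC(C)(C)O2)C1C | intermediate
13 | acylketene: 6-[(3S)-4,5-dimethyl-3,4-dihydro-2H-pyrrol-3-yl]hex-1-ene-1,3-dione (not isolated) | CC1=NC[C@@H](CCC(=O)C=C=O)C1C | intermediate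
14 | (3aS,8aR)-1,8a-dimethyl-3,3a,4,5-tetrahydrocyclohepta[c]pyrrole-6,8(7H,8aH)-dione (rings C and E; C12 and C10 ketones) | CC1=NC[C@H]2CCC(=O)CC(=O)[C@@]12C | intermediate
15 | 3-[(tert-butyldimethylsilyl)oxy]propanal | O=CCCO[Si](C)(C)C(C)(C)C | starting material
16 | nitroethane | CC[N+](=O)[O-] | starting material
17 | 1-[(tert-butyldimethylsilyl)oxy]-4-nitropentan-3-ol (not isolated) | CC(C(O)CCO[Si](C)(C)C(C)(C)C)[N+](=O)[O-] | intermediate
18 | tert-butyldimethyl{[(3E)-4-nitropent-3-en-1-yl]oxy}silane | C/C(=C\CCO[Si](C)(C)C(C)(C)C)[N+](=O)[O-] | intermediate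
19 | Michael adduct: 14 carrying on C11 a 1-[(tert-butyldimethylsilyl)oxy]-4-nitropentan-3-yl group (not isolated) | CC1=NC[C@H]2CCC(=O)C(C(CCO[Si](C)(C)C(C)(C)C)C(C)[N+](=O)[O-])C(=O)[C@@]12C | intermediate
20 | tricycle of rings B, C, E: O9–C8–C7–C6 closed onto C10 as the enol ether C10=C11; C6 bears a 1-nitroethyl group; C12 ketone; C17=N19 ketimine | CC1=NC[C@H]2CCC3=C(C(CCO3)C(C)[N+](=O)[O-])C(=O)[C@@]12C | intermediate
21 | as 20, with an acetyl group on C6 (C5 ketone, C13 methyl) | CC1=NC[C@H]2CCC3=C(C(CCO3)C(C)=O)C(=O)[C@@]12C | intermediate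
22 | (S)-4-methyldihydrofuran-2(3H)-one | O1C[C@@H](C)CC1=O | starting material
23 | (3S,4R)-3-hydroxy-4-methyldihydrofuran-2(3H)-one | O1C[C@@H](C)[C@H](O)C1=O | intermediate
24 | (3S,4R)-3-[(tert-butyldimethylsilyl)oxy]-4-methyldihydrofuran-2(3H)-one | O1C[C@@H](C)[C@H](O[Si](C)(C)C(C)(C)C)C1=O | intermediate
25 | (2S,3R)-2-[(tert-butyldimethylsilyl)oxy]-4-hydroxy-N-methoxy-N,3-dimethylbutanamide | OC[C@@H](C)[C@H](O[Si](C)(C)C(C)(C)C)C(=O)N(C)OC | intermediate
26 | (2S,3S)-2-[(tert-butyldimethylsilyl)oxy]-4-chloro-N-methoxy-N,3-dimethylbutanamide | ClC[C@@H](C)[C@H](O[Si](C)(C)C(C)(C)C)C(=O)N(C)OC | intermediate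
27 | β-diketone: 21 acylated at C13; side chain C5(=O)–C13H2–C14(=O)–C29H(OTBS)–C27H(CH3)–C26H2Cl, configured as in 26 | CC1=NC[C@H]2CCC3=C(C(CCO3)C(=O)CC(=O)[C@@H](O[Si](C)(C)C(C)(C)C)[C@H](C)CCl)C(=O)[C@@]12C | intermediate
28 | hydroxyfulvene of rings A, B, C, E: C5–OH, C5=C6, C10=C11, C12=C13; C13 bears the C14 ketone chain; C17=N19 ketimine | OC1=C2CCOC3=C2C(=C1C(=O)[C@@H](O[Si](C)(C)C(C)(C)C)[C@H](C)CCl)[C@@]1(C)C(C)=NC[C@H]1CC3 | intermediate
29 | C5 acetate of 28 | CC(=O)OC1=C2CCOC3=C2C(=C1C(=O)[C@@H](O[Si](C)(C)C(C)(C)C)[C@H](C)CCl)[C@@]1(C)C(C)=NC[C@H]1CC3 | intermediate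
30 | C26 iodide corresponding to 29 (not isolated) | CC(=O)OC1=C2CCOC3=C2C(=C1C(=O)[C@@H](O[Si](C)(C)C(C)(C)C)[C@H](C)CI)[C@@]1(C)C(C)=NC[C@H]1CC3 | intermediate
31 | ring D aldol adduct: C16–C14 bond, tertiary C14–OH, C17=N19 ketimine, C26–I (not isolated) | CC(=O)OC1=C2CCOC3=C2C2=C1[C@@](O)([C@@H](O[Si](C)(C)C(C)(C)C)[C@H](C)CI)CC1=NC[C@@H](CC3)[C@@]21C | intermediate
32 | hexacyclic iminium iodide: N19–C26 bond closed, C17=N19+, C29–OTBS (not isolated) | CC(=O)OC1=C2CCOC3=C2C2=C1[C@]1(O)CC4=[N+](C[C@@H](CC3)[C@@]24C)C[C@@H](C)[C@@H]1O[Si](C)(C)C(C)(C)C.[I-] | intermediate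
33 | hexacyclic triol: the target with a secondary alcohol at C29 in place of the ketone | CC(=O)OC1=C2CCOC3=C2C2=C1[C@]1(O)C[C@@]4(O)N(C[C@@H](CC3)[C@@]24C)C[C@@H](C)[C@@H]1O | intermediate
34 | CNP0309418.1 | CC(=O)OC1=C2CCOC3=C2C2=C1[C@]1(O)C[C@@]4(O)N(C[C@@H](CC3)[C@@]24C)C[C@@H](C)C1=O | target

**Totals**
Total step count: 18.
Longest linear sequence: 13 steps (steps 1 to 6, 8, 9 and 14 to 18).

**Steps most likely to fail**

1. Step 6 (Proposed new method). What may go wrong: the acylketene is intercepted by the imine nitrogen (N-acylation or oxazinone formation, within the molecule or between molecules) before the enamine tautomer can deliver C24. The fallback uses known chemistry, sets out from 10 and returns at 14. Nitro ketone 10 is converted with Me3SiCl, NaI and Et3N in MeCN into its more substituted trimethylsilyl enol ether F1. Heating F1 in toluene at 110 °C releases the acylketene, which is captured at carbon by the silyl enol ether (the known capture of dioxinone-derived acylketenes by silyl enol ethers). Aqueous acidic work-up gives nitro triketone F2; its C24 epimers are separated at this point because ring E is not yet there to relay C21. Zn and aqueous HCl then reduce the nitro group and the amine condenses with the acetyl ketone to give 14.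

2. Step 17. What may go wrong: alkylation at C16 through the enamine tautomer, or at the tertiary C14 hydroxyl, outruns N-alkylation, or the aldol equilibrium stays on the open side. The fallback sets out from 29 and returns at 33. Compound 29 is treated with Me3SiOTf and iPr2NEt in CH2Cl2 at −78 °C, so that the N-silyl enamine adds to the silyl-activated C14 ketone and the adduct is held as tertiary silyl ether F3 (the C14 epimer able to bridge is carried on). F3 is heated with NaI in MeCN without acid or base, so that the imine nitrogen is the only nucleophile present in quantity, and aqueous NaHCO3 converts the iminium salt into bis-silylated carbinolamine F4. HF·pyridine removes both silyl groups to give 33.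

3. Step 15. What may go wrong: the stabilised diketone carbon fails to add to the hindered vinylogous-ester carbonyl C12, or the diketone oxygen displaces the chloride. The fallback sets out from 21 (with 26) and returns at 28. Methyl ketone 21 is cyclised first through its more nucleophilic simple enolate (KOtBu, tBuOH) to dienone F5. Iodination with I2 and pyridine at the nucleophilic α-carbon C13 gives iodo dienone F6. Amide 26 is reduced with iBu2AlH to aldehyde F7. Nozaki–Hiyama–Kishi coupling of F6 with F7 (CrCl2, NiCl2 cat., DMF) gives allylic alcohol F8, and Dess–Martin oxidation gives the acyl dienone, which enolises to 28.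

**Further compounds**
F1 | step 6 | trimethylsilyl enol ether of 10 at C17=C24 (either geometry) | CC(O[Si](C)(C)C)=C(C)[C@@H](C[N+](=O)[O-])CCC1=CC(=O)OC(C)(C)O1
F2 | step 6 | nitro triketone: cycloheptane-1,3-dione ring C bearing on C24 methyl and acetyl and on C21 nitromethyl | CC(=O)[C@]1(C)C(=O)CC(=O)CC[C@@H]1C[N+](=O)[O-]
F3 | step 17 | ring D aldol adduct of 29 as its C14 trimethylsilyl ether (C26–Cl, C17=N19) | CC(=O)OC1=C2CCOC3=C2C2=C1[C@@](O[Si](C)(C)C)([C@@H](O[Si](C)(C)C(C)(C)C)[C@H](C)CCl)CC1=NC[C@@H](CC3)[C@@]21C
F4 | step 17 | hexacyclic carbinolamine with C14–OSiMe3 and C29–OTBS | CC(=O)OC1=C2CCOC3=C2C2=C1[C@]1(O[Si](C)(C)C)C[C@@]4(O)N(C[C@@H](CC3)[C@@]24C)C[C@@H](C)[C@@H]1O[Si](C)(C)C(C)(C)C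
F5 | step 15 | tetracyclic dienone of rings A, B, C, E (C5 ketone, C13–H, C12=C13, C10=C11) | CC1=NC[C@H]2CCC3=C4C(CCO3)C(=O)C=C4[C@@]12C
F6 | step 15 | C13 iodide of F5 | CC1=NC[C@H]2CCC3=C4C(CCO3)C(=O)C(I)=C4[C@@]12C
F7 | step 15 | (2S,3S)-2-[(tert-butyldimethylsilyl)oxy]-4-chloro-3-methylbutanal | ClC[C@@H](C)[C@H](O[Si](C)(C)C(C)(C)C)C=O
F8 | step 15 | allylic alcohol from F6 and F7 (C13–C14 bond, C14 secondary alcohol) | CC1=NC[C@H]2CCC3=C4C(CCO3)C(=O)C(C(O)[C@@H](O[Si](C)(C)C(C)(C)C)[C@H](C)CCl)=C4[C@@]12C
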